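## Structural features

The target is a spiro[4.5]decane in which cyclopentane ring B (C9, C10, C11, C12, C28) and cyclohexane ring A (C12, C13, C18, C23, C24, C25) share the quaternary carbon C12; atom labels are the positions in the target SMILES. Ring B carries the secondary alcohol C28 and, next to it at C9, a 1-(hydroxymethyl)triene chain (C6=C5, C4=C3, C2=C1) that ends in a prenyl unit. Ring A carries a 3-hydroxypropyl chain at C13, a tetrasubstituted exocyclic enal at C18=C19 and the methyl carbinol C25. The five stereocentres (9S, 12S, 13R, 25S, 28R) are contiguous around C12: O29, C14 and O27 all lie on the C28 face of ring A, C6 is cis to O29 on ring B, and C25 is trans to O29 across ring B. Three alkenes are stereodefined: C5=C6 (C4 cis to C9), C3=C4 (E) and C18=C19 (methyl C20 cis to C13, formyl C21 cis to C23). The fragile parts are the cross-conjugated triene with its allylic primary alcohol (acid, oxidants, cycloaddition), the enal with a γ-hydrogen at C13 (base, geometric drift), and two primary allylic positions (C7 and C21) that a late oxidation could not tell apart. The real difficulty is the all-carbon spiro centre flanked by C28, C13 and C25, the placement of C14 on the more crowded face next to O29, and the geometry of the tetrasubstituted enal. The key step uses the position of C12 between the oxygenated C28 of ring B and C25 of ring A: a C11=C12 cyclopentene with a silyloxy group on C28 accepts an alkenylpalladium centred on C25 and tethered through C24–C23–C18–C13, so ring A and the spiro centre form together and leave a C25=C26 methylene and a C10=C11 alkene.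

## Logic of the disconnections

43 is traced to 41 through 42 by cutting no carbon–carbon bond: the C7–O29 ester bond is restored as a lactone and C21 is masked as a dimethyl acetal. The lactone keeps C7 and O29 tied and activates C6, and the acetal hides the enal from bases and hydrides. The only late redox event is then a hydride reduction, which must stop at the allylic diol and leave the triene alone, and the unmasking must be mild enough for the trienyl carbinol.

41 goes back through 40 and 38 to 33 and 37 by cutting C5=C6. This brings in the whole ten-carbon triene at the end, so 33 contains no polyene. The forward aldol condensation must place C4 anti to the lactone carbonyl, which is the geometry expected to be favoured when the elimination is run under equilibrating conditions.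

37 is cut at C2–C3 into 35 and 36, and 35 comes from 34 by changing the carbonyl into an alkenyl triflate. The forward steps need kinetic enolisation on the methyl side and an E-selective coupling.

33 is cut at C6–C9 to 32, which comes from 30 by acylation of O29. A carbenoid tethered to O29 can only reach the C9–H bond on its own face through a five-membered transition state, so C28 is copied onto C9. The demands are site selectivity for C9–H, a protected O27 and no reactive alkene nearby.

30, 29 and 28 go back to 27 and 26 by cutting C18–C19. The enal is derived from the C18 ketone by adding an isopropenyl nucleophile and transposing the tertiary allylic alcohol oxidatively. The forward step must put C21 on the C23 side. It is placed before the triene exists so that chromium and acid never meet the polyene.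

26 goes back through 25 and 23 to 21 and 22 by cutting C13–C14. C13 is the neopentyl, less accessible α-position, so C23 is blocked as the enone in 21. C14 is brought in as an alkylidene so that the last bond made at C13 is a C–H bond from the open face. A direct alkylation would deliver carbon from that same face and put C14 on the side away from O29. One hydrogenation then saturates C13=C14, C23=C24 and C10=C11, and it must be face-selective at C13.

21 goes back through 19, 18 and 17 to 16 by functional-group changes only: dehydrogenation at C23–C24, release of the C18 ketone, and orthogonal protection of O29 (acyl) and O27 (silyl).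

16 goes back through 14 and 12 to 11 by cutting C25–O27. A hydroxyl-directed epoxidation with VO(acac)2 would have to choose between two homoallylic alkenes (C25=C26 and C10=C11). A carbonate tether on O29 can only close a fused six-membered ring at C25, and it delivers O27 to the C28 face. The forward iodocyclisation must tolerate a ring that is trans-fused to ring B.

11 is cut at C12–C25 to 10. This is the key step: one bond closes ring A and creates the spiro centre. It requires attack anti to the C28 silyl ether and exo closure.

10 goes back through 9 and 8 to 3 and 6 by cutting C12–C13. An alkenyllithium opens an epoxide, the carbinol is oxidised and the ketone is protected. This avoids strong base next to the bromoalkene, which an acyl-anion route would need. The β,γ-unsaturated ketone 9 must be ketalised without conjugation.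

3 goes back through 2 to 1, where C28 is set by a catalytic reduction. 6 goes back through 5 to 4 by cutting C23–C24 (allyl–allyl coupling) and removing the epoxide oxygen.

## Other disconnections considered

Alternative 1: The cut is C12–C28, with ring A taken from an aromatic precursor as a 4-hydroxy-4-methylcyclohexadienone. In the forward step the selenoester A1 releases an acyl radical at C28 under (Me3Si)3SiH and AIBN. The radical adds 5-exo to C12, the β-carbon of the dienone, and the α-keto radical at C13 is reduced to give the diketone A2.
- In its favour: the nucleophilic acyl radical and the enone are polarity-matched, and the step tolerates the free tertiary alcohol. C25 arrives already as the methyl carbinol, and A2 keeps the C23=C24 enone that blocks C23. On these two points it is better than the chosen plan, which spends steps 9–11 and 15 on them.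
- Against it here: the absolute configuration rests on desymmetrising an achiral dienone, and the face of attack at C12 then depends on the small difference between OH and CH3 at C25. C28 emerges as a ketone, so its reduction must be chemoselective against the C18 carbonyl. A hydride delivered from O27 would point O29 the right way, so on that count the two plans are equal.
- Comparison: structurally both plans make C12 by an exo closure onto a trisubstituted alkene next to an oxygenated centre (equal). Mechanistically the radical step is metal-free and at least as robust (equal or better). In the chosen plan the relay starts from a catalytic ketone reduction of wide scope, which is the firmer footing. In step count to the spiro core the alternative is shorter (better).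

Alternative 2: The cut is C23–C24, on the side of ring A remote from the spiro centre. In the forward step the silyl enol ether A3 is oxidised at the anode to a radical cation. C23 attacks the isopropenyl methylene C24, and the C25 cation is captured by the carbonyl oxygen of the C28 tert-butyl carbonate to give the cyclic carbonate A4.
- In its favour: ring A, the C25 carbinol and its configuration arise in one step. The oxygen is delivered from O29 by the same tether logic as step 10 (equal). A4 has the C13 chain and a saturated C18 ketone in place, so blocking, dehydrogenation and hydrogenation are not needed (better).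
- Against it here: the hard part moves into the open-chain precursor. A3 must already hold the quaternary C12 and the adjacent C13 centre, made without help from ring A. The electrolysis must also spare the other oxidisable groups and win against desilylation.
- Comparison: structurally the chosen plan creates the quaternary centre in the ring-forming step, whereas the alternative needs it beforehand (chosen plan better). Mechanistically both are substrate-controlled, but the anodic coupling with cation capture has less precedent for this ring size. In step economy after ring closure the alternative is better, and overall the two are about equal.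

Alternative 3: The cut is C6–C9. In the forward step Rh2(OAc)4 turns the diazoacetate A5 into a carbenoid at C6, which inserts into the C9–H bond cis to O29 and gives the cis-fused lactone A6.
- In its favour: the transfer of C28 to C9 is stereospecific. The chosen plan uses the same bond construction in step 24, so on this bond the two are equal. A5 has no alkene in ring A, so site selectivity could be cleaner than for 32 (better on that point).
- Against it as the strategy-bearing step: it closes no carbocycle and builds no quaternary centre. It presupposes A5 with four stereocentres, so the core problem is left to other chemistry. Keeping C18 as a ketal also postpones the enal until after the triene is present, which means acid and oxidant at the end.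
- Comparison: structurally it solves the least demanding centre. Mechanistically it is equal. In step count for this bond it is equal, and the difference lies only in what carries the plan and in the order of events.

Key step: step 8

Remark: 2-bromocyclopent-2-en-1-one and 3-[(tert-butyldimethylsilyl)oxy]propanal are taken as purchasable; atom labels C1–C35 are the positions in the target SMILES.

## Steps

Step 1
Reactants: 1 2-bromocyclopent-2-en-1-one
Product: 2 (1R)-2-bromocyclopent-2-en-1-ol
Conditions: (S)-2-methyl-CBS-oxazaborolidine (10 mol%), BH3·SMe2, THF, −20 °C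
Reagents that add atoms: none
Why: Corey–Bakshi–Shibata reduction; the ketone should bind the catalyst boron anti to its larger α-bromovinyl flank, so hydride from the coordinated borane reaches one face and sets C28 as R. α-Substituted cyclic enones are standard substrates for this reduction.

Step 2
Reactants: 2 (1R)-2-bromocyclopent-2-en-1-ol
Product: 3 [(1R)-2-bromocyclopent-2-en-1-yl]oxy(tert-butyl)dimethylsilane
Conditions: TBSCl, imidazole, DMF, rt
Reagents that add atoms: tert-butyl(chloro)dimethylsilane, CC(C)(C)[Si](C)(C)Cl
Why: Standard silylation of a secondary alcohol; the bulky silyl group is chosen because it must shield one face of the cyclopentene in step 8.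

Step 3
Reactants: 4 2,3-dibromoprop-1-ene
Product: 5 2-bromohexa-1,5-diene
Conditions: allylmagnesium bromide, Et2O, 0 °C → rt
Reagents that add atoms: allylmagnesium bromide, C=CC[Mg]Br
Why: Allyl–allyl coupling of a Grignard reagent with the allylic bromide; the vinylic bromide is inert, and SN2 and SN2' attack give the same product.

Step 4
Reactants: 5 2-bromohexa-1,5-diene
Product: 6 2-(3-bromobut-3-en-1-yl)oxirane (racemic)
Conditions: mCPBA, CH2Cl2, 0 °C → rt
Reagents that add atoms: 3-chloroperoxybenzoic acid, OOC(=O)c1cccc(Cl)c1
Why: Prilezhaev epoxidation; the monosubstituted alkene is much more nucleophilic than the bromoalkene, so only it should react.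

Step 5
Reactants: 3 [(1R)-2-bromocyclopent-2-en-1-yl]oxy(tert-butyl)dimethylsilane; 6 2-(3-bromobut-3-en-1-yl)oxirane
Product: 8 5-bromo-1-[(5R)-5-(tert-butyldimethylsilyloxy)cyclopent-1-en-1-yl]hex-5-en-2-ol (both carbinol epimers), via alkenyllithium 7 (not isolated)
Conditions: t-BuLi (2.0 equiv), Et2O, −78 °C; then 6, BF3·OEt2, −78 °C
Reagents that add atoms: none
Why: Bromine–lithium exchange followed by BF3-assisted opening of the terminal epoxide at its CH2 carbon by the alkenyllithium, which forms C12–C13. The new carbinol centre (C18) is oxidised in the next step, so its configuration does not matter.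

Step 6
Reactants: 8 5-bromo-1-[(5R)-5-(tert-butyldimethylsilyloxy)cyclopent-1-en-1-yl]hex-5-en-2-ol
Product: 9 5-bromo-1-[(5R)-5-(tert-butyldimethylsilyloxy)cyclopent-1-en-1-yl]hex-5-en-2-one
Conditions: Dess–Martin periodinane, NaHCO3, CH2Cl2, 0 °C → rt
Reagents that add atoms: none
Why: Dess–Martin oxidation; the buffered, near-neutral medium should keep the β,γ-unsaturated ketone from moving into conjugation.

Step 7
Reactants: 9 5-bromo-1-[(5R)-5-(tert-butyldimethylsilyloxy)cyclopent-1-en-1-yl]hex-5-en-2-one
Product: 10 bromodiene ketal, tert-butyl{[(1R)-2-{[2-(3-bromobut-3-en-1-yl)-1,3-dioxolan-2-yl]methyl}cyclopent-2-en-1-yl]oxy}dimethylsilane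
Conditions: TMSOCH2CH2OTMS, TMSOTf (5 mol%), CH2Cl2, −78 → −20 °C
Reagents that add atoms: 1,2-bis(trimethylsilyloxy)ethane, C[Si](C)(C)OCCO[Si](C)(C)C
Why: Silyl-transfer ketalisation under aprotic conditions at low temperature; it is known to ketalise β,γ-unsaturated ketones without double-bond shift and should spare the allylic silyl ether.

Step 8
Reactants: 10 bromodiene ketal
Product: 11 spiro diene (ring A closed at C12; C28 silyl ether; C18 dioxolane; C25=C26 methylene; C10=C11 alkene)
Conditions: Pd(OAc)2 (10 mol%), PPh3 (30 mol%), Ag2CO3 (2 equiv), MeCN, 80 °C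
Reagents that add atoms: none
Why: Zerovalent palladium, formed from Pd(OAc)2 and PPh3, inserts into the C25–Br bond, and silver takes the bromide to leave a cationic alkenylpalladium. This adds syn across C11=C12 in a 6-exo-trig carbopalladation that bonds C25 to C12, closes ring A and places palladium on C11. C11 has no hydrogen on the C12 side, so syn β-hydride elimination takes a hydrogen from C10 and gives the C10=C11 alkene; the silver carbonate absorbs HBr and should limit re-addition of the palladium hydride and double-bond migration. The closest known reaction type is the intramolecular Heck spirocyclisation that builds all-carbon quaternary centres on cyclic trisubstituted alkenes. The one new stereocentre, C12, is controlled by the silyloxy group on the adjacent allylic C28: it covers its own face, so C25 should enter anti to O29 and the C13 tether ends up syn to it, as the target requires. The step needs this facial selectivity and exo closure; 7-endo attack at C11 would put palladium on the fully substituted C12 and is disfavoured by ring size and substitution.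

Step 9
Reactants: 11 spiro diene
Product: 12 spiro dienol (C28–OH free)
Conditions: Bu4NF, THF, rt → 40 °C
Reagents that add atoms: none
Why: Fluoride cleavage of the silyl ether; the ketal and both alkenes are inert.

Step 10
Reactants: 12 spiro dienol
Product: 14 cyclic iodocarbonate (O29–C(=O)–O27 bridging C28 and C25; C26 iodomethyl), via lithium carbonate 13 (not isolated)
Conditions: n-BuLi, THF, −78 °C; CO2, −78 → 0 °C; I2, 0 °C → rt
Reagents that add atoms: carbon dioxide, O=C=O; iodine, II
Why: Iodocarbonate cyclisation: the lithium alkyl carbonate closes 6-exo onto the iodine-activated C25=C26 alkene at its fully substituted carbon. Only this alkene gives a fused six-membered carbonate (closure onto C10=C11 would need a bridged ring), so the reaction is chemoselective. The tether can deliver O27 only to the C28 face of ring A, which is the configuration of C25 in the target.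

Step 11
Reactants: 14 cyclic iodocarbonate
Product: 16 diol (C28–OH, C25 methyl carbinol; C10=C11; C18 dioxolane), via epoxy alcohol 15 (not isolated)
Conditions: LiAlH4, THF, 0 °C → rt
Reagents that add atoms: none
Why: Hydride reduces the carbonate to the two alkoxides and methanol; the C25 alkoxide displaces the neighbouring iodide to give the epoxide, which hydride opens at its CH2 carbon, so C26 becomes the methyl group with the C25 configuration unchanged.

Step 12
Reactants: 16 diol
Product: 17 C28 pivalate
Conditions: t-BuCOCl, pyridine, DMAP (cat.), CH2Cl2, rt → 40 °C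
Reagents that add atoms: 2,2-dimethylpropanoyl chloride, CC(C)(C)C(Cl)=O
Why: Acylation is selective for the secondary over the tertiary alcohol; a pivalate has no α-hydrogen, tolerates the amide bases to come, and adds bulk on the C28 face of C13.

Step 13
Reactants: 17 C28 pivalate
Product: 18 C28 pivalate C25 triethylsilyl ether
Conditions: Et3SiOTf, 2,6-lutidine, CH2Cl2, −78 → 0 °C
Reagents that add atoms: triethylsilyl trifluoromethanesulfonate, CC[Si](CC)(CC)OS(=O)(=O)C(F)(F)F
Why: A silyl triflate is reactive enough to silylate the hindered tertiary alcohol, and the cold, buffered medium should leave the ketal alone.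

Step 14
Reactants: 18 C28 pivalate C25 triethylsilyl ether
Product: 19 C18 ketone
Conditions: PPTS, acetone–H2O (10:1), 55 °C
Reagents that add atoms: water, O
Why: Mild acid-catalysed ketal hydrolysis; the pivalate and the hindered tertiary silyl ether should survive.

Step 15
Reactants: 19 C18 ketone
Product: 21 enone (C23=C24 conjugated with C18=O), via silyl enol ether 20 (not isolated)
Conditions: LiN(i-Pr)2, Me3SiCl, THF, −78 °C; then Pd(OAc)2 (1.1 equiv), MeCN, rt
Reagents that add atoms: chlorotrimethylsilane, C[Si](C)(C)Cl (its atoms are carried by 20 only)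
Why: Saegusa–Ito oxidation: kinetic enolisation occurs at C23 because C13 is neopentyl, and only C23–C24 can be dehydrogenated since C12 has no hydrogen. The enone blocks C23 for the next step.

Step 16
Reactants: 21 enone; 22 3-[(tert-butyldimethylsilyl)oxy]propanal
Product: 23 aldol adduct (C13–C14 bond; C14 carbinol; mixture of epimers at C13 and C14)
Conditions: LiN(i-Pr)2, THF, −78 °C; then 22
Reagents that add atoms: none
Why: Kinetic α'-deprotonation of the enone can occur only at C13, and the cross-conjugated enolate adds to the aldehyde (aldol addition). Both new centres are removed in step 17.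

Step 17
Reactants: 23 aldol adduct
Product: 25 cross-conjugated dienone (C13=C14 exocyclic, C23=C24 endocyclic), via mesylate 24 (not isolated)
Conditions: MsCl, Et3N, CH2Cl2, 0 °C; then DBU, rt
Reagents that add atoms: methanesulfonyl chloride, CS(=O)(=O)Cl (its atoms are carried by 24 only)
Why: Mesylation and E1cB elimination of the β-hydroxy ketone; either alkene geometry serves, because the alkene is hydrogenated next.

Step 18
Reactants: 25 cross-conjugated dienone
Product: 26 saturated ketone (C13 hydroxypropyl chain as its TBS ether on the C28 face; ring B saturated)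
Conditions: H2 (1 atm), 10% Pd/C, EtOAc, rt
Reagents that add atoms: none
Why: Heterogeneous hydrogenation saturates C13=C14, C23=C24 and C10=C11 in one operation. Hydrogen should reach C13 from the C11 face of ring A, because the C28 pivalate (O29 is syn to C13 across the C12–C28 bond) and the C25 silyloxy group cover the other face; C14 is thereby placed on the C28 face. Esters, silyl ethers and the ketone are inert under these neutral conditions.

Step 19
Reactants: 26 saturated ketone
Product: 27 isopropenyl carbinol (tertiary allylic alcohol at C18; either C18 epimer)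
Conditions: CH2=C(CH3)MgBr, CeCl3, THF, −78 °C
Reagents that add atoms: isopropenylmagnesium bromide, C=C(C)[Mg]Br
Why: Organocerium 1,2-addition; the low basicity should avoid enolisation and so protect the C13 centre, and the pivalate is not attacked at −78 °C. The C18 configuration is lost in step 20.

Step 20
Reactants: 27 isopropenyl carbinol
Product: 28 enal (C18=C19 tetrasubstituted; C20 methyl cis to C13, C21 formyl cis to C23)
Conditions: pyridinium chlorochromate [C5H5NH][CrO3Cl], NaOAc, 4 Å MS, CH2Cl2, rt
Reagents that add atoms: pyridinium chlorochromate, [O-][Cr](=O)(=O)Cl.c1cc[nH+]cc1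
Why: Babler–Dauben oxidative transposition: the chromate ester of the tertiary allylic alcohol undergoes a [3,3] shift to C21 and the primary chromate is oxidised to the aldehyde. In the chair-like shift the migrating terminus C21 should turn towards the unsubstituted C23 and away from C13 with its chain, which leaves C20 cis to C13. A minor geometric isomer, if formed, should be separable at this stage.

Step 21
Reactants: 28 enal
Product: 29 enal dimethyl acetal
Conditions: HC(OMe)3, PPTS (cat.), MeOH, 0 °C
Reagents that add atoms: trimethyl orthoformate, COC(OC)OC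
Why: Acetalisation with an orthoformate as water scavenger; short exposure at 0 °C should spare the primary TBS ether. The acetal hides the enal from the amide base and hydride reagents used later.

Step 22
Reactants: 29 enal dimethyl acetal
Product: 30 C28 alcohol (pivalate removed)
Conditions: i-Bu2AlH, CH2Cl2, −78 °C; KNaC4H4O6 (aq.)
Reagents that add atoms: none
Why: Reductive cleavage of the pivalate; the acetal, both silyl ethers and the tetrasubstituted alkene do not react with the hydride.

Step 23
Reactants: 30 C28 alcohol
Product: 32 C28 diazoacetate, via tosylhydrazone ester 31 (not isolated)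
Conditions: TsNHN=CHCOCl, PhNMe2, CH2Cl2, 0 °C; then Et3N, rt
Reagents that add atoms: 2-[2-(4-methylbenzenesulfonyl)hydrazinylidene]acetyl chloride, Cc1ccc(cc1)S(=O)(=O)NN=CC(Cl)=O
Why: Acylation of the secondary alcohol by the glyoxylyl chloride tosylhydrazone, then base-induced loss of sulfinate (Bamford–Stevens-type fragmentation) gives the diazoacetate in one flask. The amine-buffered medium leaves the acetal intact.

Step 24
Reactants: 32 C28 diazoacetate
Product: 33 cis-fused γ-lactone (C6–C9 bond; O29–C7(=O)–C6–C9–C28 ring)
Conditions: Rh2(OAc)4 (1 mol%), CH2Cl2, reflux, slow addition of 32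
Reagents that add atoms: none
Why: Rhodium carbenoid C–H insertion: the five-membered transition state can reach only the C9–H bond on the O29 face, because C12 has no hydrogen, so the lactone is cis-fused and C9 takes its configuration from C28. O27 is silylated, which excludes O–H insertion, and the hindered tetrasubstituted alkene is a poor partner for cyclopropanation.

Step 25
Reactants: 34 6-methylhept-5-en-2-one
Product: 35 6-methylhepta-1,5-dien-2-yl trifluoromethanesulfonate
Conditions: LiN(i-Pr)2, THF, −78 °C; PhNTf2, −78 → 0 °C
Reagents that add atoms: N-phenylbis(trifluoromethanesulfonimide), FC(F)(F)S(=O)(=O)N(c1ccccc1)S(=O)(=O)C(F)(F)F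
Why: Kinetic deprotonation of the methyl ketone on its methyl side and O-triflation of the enolate give the terminal alkenyl triflate.

Step 26
Reactants: 35 6-methylhepta-1,5-dien-2-yl trifluoromethanesulfonate; 36 prop-2-enal
Product: 37 (2E)-8-methyl-4-methylidenenona-2,7-dienal
Conditions: Pd(OAc)2 (5 mol%), Bu4NCl, NaHCO3, DMF, 40 °C
Reagents that add atoms: none
Why: Heck coupling of an alkenyl triflate with an acceptor alkene under chloride-assisted, phosphine-free conditions; syn insertion and syn β-hydride elimination give the E-enal.

Step 27
Reactants: 33 cis-fused γ-lactone; 37 (2E)-8-methyl-4-methylidenenona-2,7-dienal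
Product: 38 β-hydroxy lactone (C5–C6 bond; mixture of epimers at C5 and C6)
Conditions: LiN(i-Pr)2, THF, −78 °C; then 37
Reagents that add atoms: none
Why: The lithium enolate of the lactone adds 1,2 to the dienal (aldol addition); the acetal and silyl ethers are stable to the base. Both new centres are removed in step 28.

Step 28
Reactants: 38 β-hydroxy lactone
Product: 40 (E)-alkylidene lactone with the complete triene, via mesylate 39 (not isolated)
Conditions: MsCl, Et3N, CH2Cl2, −20 °C; then DBU, 0 °C → rt
Reagents that add atoms: methanesulfonyl chloride, CS(=O)(=O)Cl (its atoms are carried by 39 only)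
Why: Mesylation and E1cB elimination; under these reversible-enolate conditions the more stable isomer, with C4 anti to the lactone carbonyl, should predominate, which is the C5=C6 geometry of the target.

Step 29
Reactants: 40 (E)-alkylidene lactone
Product: 41 desilylated lactone (C16–OH and C25–OH free; C21 acetal)
Conditions: Bu4NF, THF, 0 °C → rt
Reagents that add atoms: none
Why: Fluoride removes the primary TBS and the tertiary triethylsilyl group; the lactone, acetal and triene do not react.

Step 30
Reactants: 41 desilylated lactone
Product: 43 target CNP0246965.4, via acetal tetraol 42 (not isolated)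
Conditions: i-Bu2AlH (excess), CH2Cl2–THF, −78 → 0 °C; then 10% aq. tartaric acid, rt
Reagents that add atoms: water, O
Why: The aluminium hydride reduces the unsaturated lactone by 1,2-addition to the allylic 1,4-diol (C7–OH and C28–OH) without touching the triene. The mildly acidic aqueous quench hydrolyses the conjugated dimethyl acetal, which is among the most labile of acetals, to the enal.

## Compound list

1 | 2-bromocyclopent-2-en-1-one | O=C1CCC=C1Br | starting material
2 | (1R)-2-bromocyclopent-2-en-1-ol | BrC1=CCC[C@H]1O | intermediate
3 | [(1R)-2-bromocyclopent-2-en-1-yl]oxy(tert-butyl)dimethylsilane | BrC1=CCC[C@H]1O[Si](C)(C)C(C)(C)C | intermediate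
4 | 2,3-dibromoprop-1-ene | C=C(Br)CBr | starting material
5 | 2-bromohexa-1,5-diene | C=C(Br)CCC=C | intermediate
6 | 2-(3-bromobut-3-en-1-yl)oxirane (racemic) | C=C(Br)CCC1CO1 | intermediate
7 | [(5R)-5-(tert-butyldimethylsilyloxy)cyclopent-1-en-1-yl]lithium | [Li]C1=CCC[C@H]1O[Si](C)(C)C(C)(C)C | intermediate (not isolated)
8 | 5-bromo-1-[(5R)-5-(tert-butyldimethylsilyloxy)cyclopent-1-en-1-yl]hex-5-en-2-ol (both C2 epimers) | C=C(Br)CCC(O)CC1=CCC[C@H]1O[Si](C)(C)C(C)(C)C | intermediate
9 | 5-bromo-1-[(5R)-5-(tert-butyldimethylsilyloxy)cyclopent-1-en-1-yl]hex-5-en-2-one | C=C(Br)CCC(=O)CC1=CCC[C@H]1O[Si](C)(C)C(C)(C)C | intermediate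
10 | bromodiene ketal, tert-butyl{[(1R)-2-{[2-(3-bromobut-3-en-1-yl)-1,3-dioxolan-2-yl]methyl}cyclopent-2-en-1-yl]oxy}dimethylsilane | C=C(Br)CCC1(OCCO1)CC2=CCC[C@H]2O[Si](C)(C)C(C)(C)C | intermediate
11 | spiro diene: C28 TBS ether, C18 dioxolane, C25=C26 methylene, C10=C11 alkene | C1C=C[C@]2(CC3(OCCO3)CCC2=C)[C@@H]1O[Si](C)(C)C(C)(C)C | intermediate
12 | spiro dienol: as 11 with C28–OH free | C1C=C[C@]2(CC3(OCCO3)CCC2=C)[C@@H]1O | intermediate
13 | lithium C28 carbonate of 12 | C1C=C[C@]2(CC3(OCCO3)CCC2=C)[C@@H]1OC(=O)[O-].[Li+] | intermediate (not isolated)
14 | cyclic iodocarbonate: carbonate bridging O29 and O27, C26 iodomethyl on C25 | C1C=C[C@]2(CC3(OCCO3)CC[C@]2(CI)OC(=O)O4)[C@@H]14 | intermediate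
15 | epoxy alcohol: C25–C26 spiro-epoxide with O27 on the C28 face, C28–OH | C1C=C[C@]2(CC3(OCCO3)CC[C@]2(C5)O5)[C@@H]1O | intermediate (not isolated)
16 | diol: C28–OH, C25 methyl carbinol, C10=C11 alkene, C18 dioxolane | C1C=C[C@]2(CC3(OCCO3)CC[C@]2(C)O)[C@@H]1O | intermediate
17 | C28 pivalate of 16 | C1C=C[C@]2(CC3(OCCO3)CC[C@]2(C)O)[C@@H]1OC(=O)C(C)(C)C | intermediate
18 | C28 pivalate C25 triethylsilyl ether | C1C=C[C@]2(CC3(OCCO3)CC[C@]2(C)O[Si](CC)(CC)CC)[C@@H]1OC(=O)C(C)(C)C | intermediate
19 | C18 ketone (C28 pivalate, C25 triethylsilyl ether, C10=C11) | C1C=C[C@]2(CC(=O)CC[C@]2(C)O[Si](CC)(CC)CC)[C@@H]1OC(=O)C(C)(C)C | intermediate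
20 | C18 trimethylsilyl enol ether (C18=C23) | C1C=C[C@]2(CC(O[Si](C)(C)C)=CC[C@]2(C)O[Si](CC)(CC)CC)[C@@H]1OC(=O)C(C)(C)C | intermediate (not isolated)
21 | enone: C23=C24 conjugated with C18=O | C1C=C[C@]2(CC(=O)C=C[C@]2(C)O[Si](CC)(CC)CC)[C@@H]1OC(=O)C(C)(C)C | intermediate
22 | 3-[(tert-butyldimethylsilyl)oxy]propanal | O=CCCO[Si](C)(C)C(C)(C)C | starting material
23 | aldol adduct: C13 bears CH(OH)CH2CH2OTBS (epimers at C13 and C14) | C1C=C[C@]2(C(C(O)CCO[Si](C)(C)C(C)(C)C)C(=O)C=C[C@]2(C)O[Si](CC)(CC)CC)[C@@H]1OC(=O)C(C)(C)C | intermediate
24 | C14 mesylate of 23 | C1C=C[C@]2(C(C(OS(C)(=O)=O)CCO[Si](C)(C)C(C)(C)C)C(=O)C=C[C@]2(C)O[Si](CC)(CC)CC)[C@@H]1OC(=O)C(C)(C)C | intermediate (not isolated)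
25 | cross-conjugated dienone: C13=C14 exocyclic (either geometry), C23=C24 | C1C=C[C@]2(C(=CCCO[Si](C)(C)C(C)(C)C)C(=O)C=C[C@]2(C)O[Si](CC)(CC)CC)[C@@H]1OC(=O)C(C)(C)C | intermediate
26 | saturated ketone: C13 3-(TBS-oxy)propyl on the C28 face, C18 ketone, rings saturated | C1CC[C@]2([C@H](CCCO[Si](C)(C)C(C)(C)C)C(=O)CC[C@]2(C)O[Si](CC)(CC)CC)[C@@H]1OC(=O)C(C)(C)C | intermediate
27 | isopropenyl carbinol: C18(OH)(isopropenyl), either C18 epimer | C1CC[C@]2([C@H](CCCO[Si](C)(C)C(C)(C)C)C(O)(C(C)=C)CC[C@]2(C)O[Si](CC)(CC)CC)[C@@H]1OC(=O)C(C)(C)C | intermediate
28 | enal: C18=C19(CH3)CHO, methyl cis to C13 | C1CC[C@]2([C@H](CCCO[Si](C)(C)C(C)(C)C)/C(=C(\C)C=O)CC[C@]2(C)O[Si](CC)(CC)CC)[C@@H]1OC(=O)C(C)(C)C | intermediate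
29 | enal dimethyl acetal (C21 as CH(OMe)2) | C1CC[C@]2([C@H](CCCO[Si](C)(C)C(C)(C)C)/C(=C(\C)C(OC)OC)CC[C@]2(C)O[Si](CC)(CC)CC)[C@@H]1OC(=O)C(C)(C)C | intermediate
30 | C28 alcohol: as 29 without the pivalate | C1CC[C@]2([C@H](CCCO[Si](C)(C)C(C)(C)C)/C(=C(\C)C(OC)OC)CC[C@]2(C)O[Si](CC)(CC)CC)[C@@H]1O | intermediate
31 | C28 glyoxylate tosylhydrazone ester | C1CC[C@]2([C@H](CCCO[Si](C)(C)C(C)(C)C)/C(=C(\C)C(OC)OC)CC[C@]2(C)O[Si](CC)(CC)CC)[C@@H]1OC(=O)C=NNS(=O)(=O)c3ccc(C)cc3 | intermediate (not isolated)
32 | C28 diazoacetate | C1CC[C@]2([C@H](CCCO[Si](C)(C)C(C)(C)C)/C(=C(\C)C(OC)OC)CC[C@]2(C)O[Si](CC)(CC)CC)[C@@H]1OC(=O)C=[N+]=[N-] | intermediate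
33 | cis-fused γ-lactone (O29–C7(=O)–C6H2–C9) | O=C1C[C@@H]2CC[C@]3([C@H](CCCO[Si](C)(C)C(C)(C)C)/C(=C(\C)C(OC)OC)CC[C@]3(C)O[Si](CC)(CC)CC)[C@@H]2O1 | intermediate
34 | 6-methylhept-5-en-2-one | CC(=O)CCC=C(C)C | starting material
35 | 6-methylhepta-1,5-dien-2-yl trifluoromethanesulfonate | C=C(OS(=O)(=O)C(F)(F)F)CCC=C(C)C | intermediate
36 | prop-2-enal (acrolein) | C=CC=O | starting material
37 | (2E)-8-methyl-4-methylidenenona-2,7-dienal | O=C/C=C/C(=C)CCC=C(C)C | intermediate
38 | β-hydroxy lactone: C6 bears CH(OH)–dienyl chain (epimers at C5 and C6) | O=C1C(C(O)/C=C/C(=C)CCC=C(C)C)[C@@H]2CC[C@]3([C@H](CCCO[Si](C)(C)C(C)(C)C)/C(=C(\C)C(OC)OC)CC[C@]3(C)O[Si](CC)(CC)CC)[C@@H]2O1 | intermediate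
39 | C5 mesylate of 38 | O=C1C(C(OS(C)(=O)=O)/C=C/C(=C)CCC=C(C)C)[C@@H]2CC[C@]3([C@H](CCCO[Si](C)(C)C(C)(C)C)/C(=C(\C)C(OC)OC)CC[C@]3(C)O[Si](CC)(CC)CC)[C@@H]2O1 | intermediate (not isolated)
40 | (E)-alkylidene lactone with the triene (C4 anti to the lactone carbonyl) | O=C1/C(=C/C=C/C(=C)CCC=C(C)C)[C@@H]2CC[C@]3([C@H](CCCO[Si](C)(C)C(C)(C)C)/C(=C(\C)C(OC)OC)CC[C@]3(C)O[Si](CC)(CC)CC)[C@@H]2O1 | intermediate
41 | desilylated lactone: C16–OH, C25–OH, C21 acetal | O=C1/C(=C/C=C/C(=C)CCC=C(C)C)[C@@H]2CC[C@]3([C@H](CCCO)/C(=C(\C)C(OC)OC)CC[C@]3(C)O)[C@@H]2O1 | intermediate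
42 | acetal tetraol: target with C21 as CH(OMe)2 | C=C(/C=C/C=C(/CO)[C@@H]1CC[C@]2([C@H](CCCO)/C(=C(\C)C(OC)OC)CC[C@]2(C)O)[C@@H]1O)CCC=C(C)C | intermediate (not isolated)
43 | CNP0246965.4 | C=C(/C=C/C=C(/CO)[C@@H]1CC[C@]2([C@H](CCCO)/C(=C(\C)C=O)CC[C@]2(C)O)[C@@H]1O)CCC=C(C)C | target

## Step count and least certain steps

Total: 30 steps (isolated products; in-flask intermediates are not counted). Longest linear sequence: 26 steps (1, 2, 5–24, 27–30).

Step 8 (key step). The most likely failure is migration of the new double bonds by re-addition of the palladium hydride, together with loss of facial selectivity at the temperature the bromoalkene needs for oxidative addition. The fallback sets out from 10 and returns at 11. 10 is treated with LiN(i-Pr)2 (2.2 equiv, THF, −78 → 0 °C) to eliminate HBr and give the terminal alkyne F1. Pd(OAc)2 and PPh3 with a little acetic acid in toluene at 60 °C should then add a palladium hydride across the alkyne with the metal on C25. The same 6-exo insertion into C11=C12 and β-hydride elimination towards C10 follow. This is an enyne cycloisomerisation of the Alder-ene type, which needs no halide, silver or stoichiometric base and runs at lower temperature.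

Step 18. The most likely failure is delivery of hydrogen to C13 from the C28 face, or epimerisation at C13 once the ketone is saturated, since the wanted epimer is the more crowded one. The fallback sets out from 21 and returns at 26. It delivers carbon instead of hydrogen from whichever face proves open. The α'-enolate of 21 (LiN(i-Pr)2, THF, −78 °C) is alkylated with allyl bromide to give the allyl enone F2. Hydroboration of the terminal alkene with Cy2BH and oxidation with NaBO3 gives the primary alcohol F3. Silylation with TBSCl and imidazole gives the silyl ether F4, and hydrogenation over Pd/C saturates C23=C24 and C10=C11 to reach 26.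

Step 20. The most likely failure is poor control of the C18=C19 geometry in the sigmatropic shift, with dehydration of the tertiary alcohol to a diene as a side path. The fallback sets out from 26 and returns at 28. It fixes the geometry by the in-plane steric difference between the two bromines of a dibromoalkene. Ramirez olefination of 26 (CBr4, PPh3, toluene, reflux) gives the dibromoalkene F5. A Stille coupling with tributyl(vinyl)stannane (Pd2(dba)3, tri(2-furyl)phosphine) should take place at the less hindered bromine, cis to C23, to give the bromodiene F6. Negishi methylation of the remaining bromine (Me2Zn, Pd(P(t-Bu)3)2) gives the methyl diene F7. Lemieux–Johnson cleavage of the terminal vinyl group (OsO4 cat., NaIO4, 2,6-lutidine) gives 28.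

Step 24. The most likely failure is carbene dimerisation, or insertion into the allylic tertiary C13–H bond through a six-membered transition state, in competition with insertion at C9–H. The fallback sets out from 30 and returns at 40, and it also replaces steps 27 and 28. It uses a less electrophilic, bulkier acceptor/acceptor carbenoid whose product is already set up for olefination. 30 is esterified with diethylphosphonoacetic acid (DCC, DMAP) to give the phosphonoacetate F8. Diazo transfer (4-acetamidobenzenesulfonyl azide, DBU) gives the diazophosphonoacetate F9. Rh2(OAc)4 in refluxing 1,2-dichloroethane should give the α-phosphono lactone F10 by the same C9–H insertion. A Horner–Wadsworth–Emmons reaction of F10 with 37 (NaH, THF, 0 °C) gives 40.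

## Further compounds

F1 | step 8 | terminal alkyne, tert-butyl{[(1R)-2-{[2-(but-3-yn-1-yl)-1,3-dioxolan-2-yl]methyl}cyclopent-2-en-1-yl]oxy}dimethylsilane | C#CCCC1(OCCO1)CC2=CCC[C@H]2O[Si](C)(C)C(C)(C)C
F2 | step 18 | allyl enone: 21 with an allyl group at C13 on the C28 face | C1C=C[C@]2([C@H](CC=C)C(=O)C=C[C@]2(C)O[Si](CC)(CC)CC)[C@@H]1OC(=O)C(C)(C)C
F3 | step 18 | primary alcohol: 21 with a 3-hydroxypropyl group at C13 | C1C=C[C@]2([C@H](CCCO)C(=O)C=C[C@]2(C)O[Si](CC)(CC)CC)[C@@H]1OC(=O)C(C)(C)C
F4 | step 18 | TBS ether of F3 | C1C=C[C@]2([C@H](CCCO[Si](C)(C)C(C)(C)C)C(=O)C=C[C@]2(C)O[Si](CC)(CC)CC)[C@@H]1OC(=O)C(C)(C)C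
F5 | step 20 | dibromoalkene: 26 with C18=CBr2 | C1CC[C@]2([C@H](CCCO[Si](C)(C)C(C)(C)C)C(=C(Br)Br)CC[C@]2(C)O[Si](CC)(CC)CC)[C@@H]1OC(=O)C(C)(C)C
F6 | step 20 | bromodiene: C18=C19(Br)(vinyl), bromine cis to C13 | C1CC[C@]2([C@H](CCCO[Si](C)(C)C(C)(C)C)/C(=C(\Br)C=C)CC[C@]2(C)O[Si](CC)(CC)CC)[C@@H]1OC(=O)C(C)(C)C
F7 | step 20 | methyl diene: C18=C19(CH3)(vinyl), methyl cis to C13 | C1CC[C@]2([C@H](CCCO[Si](C)(C)C(C)(C)C)/C(=C(\C)C=C)CC[C@]2(C)O[Si](CC)(CC)CC)[C@@H]1OC(=O)C(C)(C)C
F8 | step 24 | C28 diethylphosphonoacetate of 30 | C1CC[C@]2([C@H](CCCO[Si](C)(C)C(C)(C)C)/C(=C(\C)C(OC)OC)CC[C@]2(C)O[Si](CC)(CC)CC)[C@@H]1OC(=O)CP(=O)(OCC)OCC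
F9 | step 24 | C28 diazo(diethoxyphosphoryl)acetate | C1CC[C@]2([C@H](CCCO[Si](C)(C)C(C)(C)C)/C(=C(\C)C(OC)OC)CC[C@]2(C)O[Si](CC)(CC)CC)[C@@H]1OC(=O)C(=[N+]=[N-])P(=O)(OCC)OCC
F10 | step 24 | α-(diethoxyphosphoryl) cis-fused γ-lactone (either C6 epimer) | O=C1C(P(=O)(OCC)OCC)[C@@H]2CC[C@]3([C@H](CCCO[Si](C)(C)C(C)(C)C)/C(=C(\C)C(OC)OC)CC[C@]3(C)O[Si](CC)(CC)CC)[C@@H]2O1
A1 | alternative 1 | Se-phenyl selenoester of the 4-hydroxy-4-methylcyclohexa-2,5-dienone carrying the C11–C10–C9–C28 chain on C12 | O=C([Se]c1ccccc1)CCCC2=CC(=O)C=C[C@]2(C)O
A2 | alternative 1 | spiro enone diketone | C1CC[C@]2(CC(=O)C=C[C@]2(C)O)C1=O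
A3 | alternative 2 | C18 trimethylsilyl enol ether with C12 isopropenyl and C28 tert-butyl carbonate | C1CC[C@](C(C)=C)([C@H](CCCO[Si](C)(C)C(C)(C)C)C(=C)O[Si](C)(C)C)[C@@H]1OC(=O)OC(C)(C)C
A4 | alternative 2 | ring-A ketone cyclic carbonate | C1CC[C@]2([C@H](CCCO[Si](C)(C)C(C)(C)C)C(=O)CC[C@]2(C)O3)[C@@H]1OC3=O
A5 | alternative 3 | C28 diazoacetate with C18 dioxolane, C25 triethylsilyl ether, C16 TBS ether | C1CC[C@]2([C@H](CCCO[Si](C)(C)C(C)(C)C)C3(OCCO3)CC[C@]2(C)O[Si](CC)(CC)CC)[C@@H]1OC(=O)C=[N+]=[N-]
A6 | alternative 3 | cis-fused γ-lactone with C18 dioxolane | O=C1C[C@@H]2CC[C@]3([C@H](CCCO[Si](C)(C)C(C)(C)C)C4(OCCO4)CC[C@]3(C)O[Si](CC)(CC)CC)[C@@H]2O1
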